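Ring A of the (2S)-flavanone carries oxygen at C5, C7 and C8a and carbon at C4a, C6 and C8 in strict alternation. This pattern is cut into a 2-prenyl-3-oxycyclobutenone (supplying C8a, C6, C5, C4a) and a prenylated methyl ynol ether (supplying C8, C7). One thermal benzannulation forms C8–C8a, C6–C7 and C4a–C8a, closes ring A with both prenyl groups and the C7 methoxy group in place, and leaves C4a as the only C–H, flanked by two oxygens. The precursor is 3-(methoxymethoxy)-2-prenylcyclobut-2-en-1-one. Directed lithiation at C4a, chromone formation and a Pd(OCOCF3)2/pyridine-oxazoline-catalysed enantioselective conjugate arylation then set C2.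

Key step: step 8

Assumption: the Pd(OCOCF3)2/t-BuPyOx catalyst is taken to differentiate the faces of the chromone as it does those of cyclic enones, which assigns the (R)-ligand to the (2S) product; if the sense is the reverse, the (S)-ligand is used with no other change.

Step 1
Reactants: 1 2-methylbut-3-en-2-ol; 2 triethyl orthoacetate
Product: 3 ethyl 5-methylhex-4-enoate
Conditions: EtCO2H (cat.), 140 °C, EtOH distilled off
Reagents that add atoms: none
Why: Johnson–Claisen rearrangement, in which acid-catalysed exchange gives the mixed ketene acetal of the tertiary allylic alcohol and its [3,3]-sigmatropic shift through a chair transition state leaves a gem-dimethyl olefin that has no geometry to control.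

Step 2
Reactants: 3 ethyl 5-methylhex-4-enoate
Product: 4 5-methylhex-4-enoic acid
Conditions: LiOH·H2O, THF/H2O, rt; then aq. HCl
Reagents that add atoms: lithium hydroxide, [Li+].[OH-]
Why: Saponification of an unhindered ethyl ester by hydroxide (acyl addition–elimination) leaves the isolated trisubstituted olefin untouched.

Step 3
Reactants: 4 5-methylhex-4-enoic acid
Product: 5 5-methylhex-4-enoyl chloride
Conditions: (COCl)2, DMF (cat.), CH2Cl2, 0 °C to rt; used crude
Reagents that add atoms: oxalyl chloride, O=C(Cl)C(Cl)=O
Why: Acyl chloride formation through the Vilsmeier-type chloroiminium species from DMF gives only gaseous by-products at low temperature, so the olefin meets HCl only briefly.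

Step 4
Reactants: 5 5-methylhex-4-enoyl chloride; 6 ethoxyacetylene
Product: 8 3-ethoxy-4-(3-methylbut-2-en-1-yl)cyclobut-2-en-1-one, via prenylketene 7 (not isolated)
Conditions: 6 (2.5 equiv), Et3N, Et2O, 0 °C to rt, slow addition of 5
Reagents that add atoms: none
Why: Dehydrochlorination by Et3N gives aldoketene 7, which is intercepted by the ynol ether in a ketene–alkyne (2+2) cycloaddition with the ketene carbonyl carbon joining the unsubstituted, nucleophilic alkyne carbon, so the prenyl group sits on the sp3 carbon C4 (racemic) at this stage, while excess 6 and slow addition hold back ketene dimerisation.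

Step 5
Reactants: 8 3-ethoxy-4-(3-methylbut-2-en-1-yl)cyclobut-2-en-1-one
Product: 9 3-hydroxy-2-(3-methylbut-2-en-1-yl)cyclobut-2-en-1-one (enol form of 2-prenylcyclobutane-1,3-dione)
Conditions: HCl (1 M aq.), THF, 0 °C to rt
Reagents that add atoms: water, O
Why: Acid hydrolysis of the vinylogous ester (addition of water at C3, loss of ethanol) gives the 1,3-dione, which settles as the conjugated enol with the prenyl group on the carbon between the two oxygens, so the C4 stereocentre disappears and the substituent arrives at C2 of the enone.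

Step 6
Reactants: 9 3-hydroxy-2-(3-methylbut-2-en-1-yl)cyclobut-2-en-1-one
Product: 10 3-(methoxymethoxy)-2-(3-methylbut-2-en-1-yl)cyclobut-2-en-1-one
Conditions: MOMCl, i-Pr2NEt, CH2Cl2, 0 °C
Reagents that add atoms: chloromethyl methyl ether, COCCl
Why: O-Alkylation of the strongly acidic vinylogous acid, in which the two oxygens of the vinylogous carboxylate are equivalent and the hard electrophile MOMCl attacks oxygen, so a single enol ether results.

Step 7
Reactants: 11 chloroacetaldehyde dimethyl acetal; 12 prenyl bromide
Product: 14 1-methoxy-5-methylhex-4-en-1-yne, via lithium methoxyacetylide 13 (not isolated)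
Conditions: Et2NH, n-BuLi (3.0 equiv each), THF, 0 °C, then 11; then 12, DMPU, −78 °C to rt
Reagents that add atoms: none
Why: Three equivalents of LiNEt2 eliminate methanol and then HCl from 11 and deprotonate the methoxyacetylene formed, and acetylide 13 is alkylated by SN2 displacement at the primary allylic carbon of 12 in the dipolar cosolvent (alkoxyacetylide alkylation).

Step 8
Reactants: 10 3-(methoxymethoxy)-2-(3-methylbut-2-en-1-yl)cyclobut-2-en-1-one; 14 1-methoxy-5-methylhex-4-en-1-yne
Product: 19 3-methoxy-5-(methoxymethoxy)-2,4-bis(3-methylbut-2-en-1-yl)phenol, via vinylketene 15 (not isolated), via vinylcyclobutenone 16 (not isolated), via dienylketene 17 (not isolated), via cyclohexadienone 18 (not isolated)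
Conditions: 14 (2 equiv), toluene, 110 °C, sealed tube, Ar; then KOH, MeOH, rt (work-up)
Reagents that add atoms: none
Why: Heating opens 10 by four-electron electrocyclic cleavage of its C1–C4 bond to vinylketene 15, whose electrophilic carbonyl carbon is attacked by the oxygen-remote carbon of ynol ether 14 in a ketene–alkyne (2+2) cycloaddition that gives vinylcyclobutenone 16, and a second four-electron opening gives dienylketene 17. Ring A is then closed by thermal six-electron (disrotatory) electrocyclisation of 17, which forms the C8a–C4a bond, and dienone 18 enolises to phenol 19; in flavanone numbering the three new bonds are C8–C8a, C6–C7 and C4a–C8a. The closest known reaction type is the Danheiser benzannulation of cyclobutenones with alkoxyalkynes to resorcinol monoethers, which tolerates 2,3-disubstituted cyclobutenones and ynol ethers with allylic side chains; the 3-oxygen substituent is the sparsely tested element and is expected mainly to raise the temperature of the first ring opening through vinylogous ester stabilisation. No stereocentre is formed. The selectivity required is the orientation of the (2+2) step, secured by the polarisation of the ynol ether (nucleophilic at the prenyl-bearing carbon) against the ketene carbonyl carbon, together with chemoselectivity over the two trisubstituted prenyl olefins, which are far poorer ketenophiles and cannot reach the ketene intramolecularly. A methyl ynol ether is used because it cannot lose an alkene by retro-ene fragmentation at this temperature, and the methanolic KOH treatment returns any phenol acylated by vinylketene.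

Step 9
Reactants: 19 3-methoxy-5-(methoxymethoxy)-2,4-bis(3-methylbut-2-en-1-yl)phenol
Product: 20 3-methoxy-1,5-bis(methoxymethoxy)-2,4-bis(3-methylbut-2-en-1-yl)benzene
Conditions: MOMCl, i-Pr2NEt, CH2Cl2, 0 °C to rt
Reagents that add atoms: chloromethyl methyl ether, COCCl
Why: Williamson-type etherification of the phenol with MOMCl masks the new hydroxyl and turns it into the second ortho-directing group.

Step 10
Reactants: 20 3-methoxy-1,5-bis(methoxymethoxy)-2,4-bis(3-methylbut-2-en-1-yl)benzene
Product: 23 1-[4-methoxy-2,6-bis(methoxymethoxy)-3,5-bis(3-methylbut-2-en-1-yl)phenyl]ethan-1-one, via aryllithium 21 (not isolated), via lithium hemiaminal adduct 22 (not isolated)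
Conditions: n-BuLi, THF, 0 °C; then MeCON(OMe)Me, −78 to 0 °C; H2O
Reagents that add atoms: N-methoxy-N-methylacetamide, CC(=O)N(C)OC
Why: Directed ortho-metalation, in which the only ring C–H lies between two MOM ethers that chelate lithium, so n-BuLi lithiates C4a in preference to the allylic-benzylic CH2 groups, followed by Weinreb ketone synthesis in which chelate 22 collapses to the methyl ketone only on quench.

Step 11
Reactants: 23 1-[4-methoxy-2,6-bis(methoxymethoxy)-3,5-bis(3-methylbut-2-en-1-yl)phenyl]ethan-1-one
Product: 25 5-hydroxy-7-methoxy-6,8-bis(3-methylbut-2-en-1-yl)-4H-chromen-4-one, via enaminone 24 (not isolated)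
Conditions: Me2NCH(OMe)2, toluene, 100 °C; concentrate; then HCl (2 M aq.), MeOH, 40 °C
Reagents that add atoms: N,N-dimethylformamide dimethyl acetal, COC(OC)N(C)C
Why: Condensation of the methyl ketone with the formamide acetal gives enaminone 24, and acid methanolysis of both MOM ethers frees two symmetry-equivalent phenols, one of which adds to the protonated enaminone and expels dimethylamine (enaminone chromone synthesis), the mild temperature limiting acid-promoted cyclisation of phenol onto prenyl.

Step 12
Reactants: 25 5-hydroxy-7-methoxy-6,8-bis(3-methylbut-2-en-1-yl)-4H-chromen-4-one; 26 [4-(tert-butyldimethylsilyloxy)phenyl]boronic acid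
Product: 27 (2S)-2-[4-(tert-butyldimethylsilyloxy)phenyl]-5-hydroxy-7-methoxy-6,8-bis(3-methylbut-2-en-1-yl)-2,3-dihydro-4H-chromen-4-one
Conditions: Pd(OCOCF3)2 (10 mol %), (R)-4-tert-butyl-2-(pyridin-2-yl)-4,5-dihydrooxazole [(R)-t-BuPyOx, 12 mol %], NH4PF6 (30 mol %), H2O (5 equiv), ClCH2CH2Cl, 60 °C, Ar
Reagents that add atoms: none
Why: Enantioselective conjugate addition of an arylboronic acid to a chromone, in which the arylpalladium intermediate formed by transmetalation to ligand-bound Pd(OCOCF3)2 (divalent palladium) inserts the enone, the tert-butyl group of the ligand decides which face of C2 receives the aryl group (catalyst control sets the 2S centre) and water protonates the resulting enolate, while argon excludes reoxidation of any zerovalent palladium and so prevents catalytic oxypalladation of the prenyl olefins.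

Step 13
Reactants: 27 (2S)-2-[4-(tert-butyldimethylsilyloxy)phenyl]-5-hydroxy-7-methoxy-6,8-bis(3-methylbut-2-en-1-yl)-2,3-dihydro-4H-chromen-4-one
Product: 28 (2S)-5-hydroxy-2-(4-hydroxyphenyl)-7-methoxy-6,8-bis(3-methylbut-2-en-1-yl)-2,3-dihydro-4H-chromen-4-one (CNP0121058.1)
Conditions: TBAF, AcOH (1:1), THF, 0 °C
Reagents that add atoms: none
Why: Fluoride-induced cleavage of the aryl silyl ether is buffered with acetic acid so that no phenoxide or enolate forms, which avoids the base-induced retro-oxa-Michael opening that would racemise C2 and exposes the prenyl groups to no strong acid.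

Compound list
1 | 2-methylbut-3-en-2-ol | CC(C)(O)C=C | starting material
2 | triethyl orthoacetate | CCOC(C)(OCC)OCC | starting material
3 | ethyl 5-methylhex-4-enoate | CCOC(=O)CCC=C(C)C | intermediate
4 | 5-methylhex-4-enoic acid | OC(=O)CCC=C(C)C | intermediate
5 | 5-methylhex-4-enoyl chloride | O=C(Cl)CCC=C(C)C | intermediate
6 | ethoxyacetylene | CCOC#C | starting material
7 | prenylketene (5-methylhexa-1,4-dien-1-one) | O=C=CCC=C(C)C | intermediate (not isolated)
8 | 3-ethoxy-4-(3-methylbut-2-en-1-yl)cyclobut-2-en-1-one (racemic) | CCOC1=CC(=O)C1CC=C(C)C | intermediate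
9 | 3-hydroxy-2-(3-methylbut-2-en-1-yl)cyclobut-2-en-1-one | O=C1CC(O)=C1CC=C(C)C | intermediate
10 | 3-(methoxymethoxy)-2-(3-methylbut-2-en-1-yl)cyclobut-2-en-1-one | O=C1CC(OCOC)=C1CC=C(C)C | intermediate
11 | chloroacetaldehyde dimethyl acetal (2-chloro-1,1-dimethoxyethane) | COC(CCl)OC | starting material
12 | prenyl bromide (1-bromo-3-methylbut-2-ene) | CC(C)=CCBr | starting material
13 | lithium methoxyacetylide | [Li]C#COC | intermediate (not isolated)
14 | 1-methoxy-5-methylhex-4-en-1-yne | COC#CCC=C(C)C | intermediate
15 | 3-(methoxymethoxy)-2-(3-methylbut-2-en-1-yl)buta-1,3-dien-1-one (vinylketene) | O=C=C(CC=C(C)C)C(=C)OCOC | intermediate (not isolated)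
16 | 3-methoxy-4-[1-(methoxymethoxy)ethenyl]-2,4-bis(3-methylbut-2-en-1-yl)cyclobut-2-en-1-one | O=C1C(CC=C(C)C)=C(OC)C1(CC=C(C)C)C(=C)OCOC | intermediate (not isolated)
17 | 3-methoxy-5-(methoxymethoxy)-2,4-bis(3-methylbut-2-en-1-yl)hexa-1,3,5-trien-1-one (dienylketene, ketene and alkoxyvinyl groups cis) | O=C=C(CC=C(C)C)/C(OC)=C(CC=C(C)C)\C(=C)OCOC | intermediate (not isolated)
18 | 3-methoxy-5-(methoxymethoxy)-2,4-bis(3-methylbut-2-en-1-yl)cyclohexa-2,4-dien-1-one | O=C1CC(OCOC)=C(CC=C(C)C)C(OC)=C1CC=C(C)C | intermediate (not isolated)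
19 | 3-methoxy-5-(methoxymethoxy)-2,4-bis(3-methylbut-2-en-1-yl)phenol | COCOc1cc(O)c(CC=C(C)C)c(OC)c1CC=C(C)C | intermediate
20 | 3-methoxy-1,5-bis(methoxymethoxy)-2,4-bis(3-methylbut-2-en-1-yl)benzene | COCOc1cc(OCOC)c(CC=C(C)C)c(OC)c1CC=C(C)C | intermediate
21 | [4-methoxy-2,6-bis(methoxymethoxy)-3,5-bis(3-methylbut-2-en-1-yl)phenyl]lithium | [Li]c1c(OCOC)c(CC=C(C)C)c(OC)c(CC=C(C)C)c1OCOC | intermediate (not isolated)
22 | lithium 1-[4-methoxy-2,6-bis(methoxymethoxy)-3,5-bis(3-methylbut-2-en-1-yl)phenyl]-1-[methoxy(methyl)amino]ethan-1-olate | [Li]OC(C)(N(C)OC)c1c(OCOC)c(CC=C(C)C)c(OC)c(CC=C(C)C)c1OCOC | intermediate (not isolated)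
23 | 1-[4-methoxy-2,6-bis(methoxymethoxy)-3,5-bis(3-methylbut-2-en-1-yl)phenyl]ethan-1-one | CC(=O)c1c(OCOC)c(CC=C(C)C)c(OC)c(CC=C(C)C)c1OCOC | intermediate
24 | (E)-3-(dimethylamino)-1-[4-methoxy-2,6-bis(methoxymethoxy)-3,5-bis(3-methylbut-2-en-1-yl)phenyl]prop-2-en-1-one | CN(C)/C=C/C(=O)c1c(OCOC)c(CC=C(C)C)c(OC)c(CC=C(C)C)c1OCOC | intermediate (not isolated)
25 | 5-hydroxy-7-methoxy-6,8-bis(3-methylbut-2-en-1-yl)-4H-chromen-4-one | O=c1ccoc2c(CC=C(C)C)c(OC)c(CC=C(C)C)c(O)c12 | intermediate
26 | [4-(tert-butyldimethylsilyloxy)phenyl]boronic acid | CC(C)(C)[Si](C)(C)Oc1ccc(B(O)O)cc1 | starting material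
27 | (2S)-2-[4-(tert-butyldimethylsilyloxy)phenyl]-5-hydroxy-7-methoxy-6,8-bis(3-methylbut-2-en-1-yl)-2,3-dihydro-4H-chromen-4-one | COc1c(CC=C(C)C)c(O)c2c(c1CC=C(C)C)O[C@H](c1ccc(O[Si](C)(C)C(C)(C)C)cc1)CC2=O | intermediate
28 | (2S)-5-hydroxy-2-(4-hydroxyphenyl)-7-methoxy-6,8-bis(3-methylbut-2-en-1-yl)-2,3-dihydro-4H-chromen-4-one | COc1c(CC=C(C)C)c(O)c2c(c1CC=C(C)C)O[C@H](c1ccc(O)cc1)CC2=O | target

Total step count: 13. Longest linear sequence: 12 steps (steps 1 to 6, then 8 to 13).

Steps most likely to fail

Step 8. The push-pull stabilised cyclobutenone may open too slowly, so that thermal decay of the ynol ether or acylation and oligomerisation of the vinylketene overtakes the benzannulation. The fallback abandons the benzannulation for classical phloroglucinol chemistry. It sets out from prenyl bromide 12, which C-prenylates commercial 2',4',6'-trihydroxyacetophenone twice (aq. KOH, 0 °C) to give 1-[2,4,6-trihydroxy-3,5-bis(3-methylbut-2-en-1-yl)phenyl]ethan-1-one F1. The non-chelated 4-hydroxyl is then methylated selectively (Me2SO4, 1 equiv, K2CO3, acetone) to give 1-[2,6-dihydroxy-4-methoxy-3,5-bis(3-methylbut-2-en-1-yl)phenyl]ethan-1-one F2. Protection of both phenols (NaH, MOMCl, DMF) brings the material back to the route at acetophenone 23.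

Step 12. Insertion may be slow at the electron-rich, fully substituted chromone, the C5 hydroxyl or the arylpalladium species may engage a prenyl olefin, or the facial selectivity may be low or opposite to the assumed sense. Premature loss of the silyl group would be harmless, since it gives 28 directly. The fallback builds the heterocycle by the chalcone route and obtains the enantiomer by separation. It sets out from acetophenone 23, which is condensed with 4-(methoxymethoxy)benzaldehyde (KOH, EtOH, rt, Claisen–Schmidt) to give (E)-1-[4-methoxy-2,6-bis(methoxymethoxy)-3,5-bis(3-methylbut-2-en-1-yl)phenyl]-3-[4-(methoxymethoxy)phenyl]prop-2-en-1-one F3. Mild HCl/MeOH removes the three MOM groups to give (E)-1-[2,6-dihydroxy-4-methoxy-3,5-bis(3-methylbut-2-en-1-yl)phenyl]-3-(4-hydroxyphenyl)prop-2-en-1-one F4. NaOAc in refluxing EtOH closes it by oxa-Michael addition to racemic 5-hydroxy-2-(4-hydroxyphenyl)-7-methoxy-6,8-bis(3-methylbut-2-en-1-yl)-2,3-dihydro-4H-chromen-4-one F5. Preparative chromatography on a cellulose tris(3,5-dimethylphenylcarbamate) stationary phase then delivers the (2S) enantiomer, which is target 28; the (2R) enantiomer can be racemised with base and recycled.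

Step 4. The aldoketene may dimerise or be consumed by amine-catalysed self-condensation faster than the ynol ether intercepts it. The fallback inverts the roles of the two partners, so that the prenyl group arrives on the alkyne and at C2 directly. It sets out from ynol ether 14, which is treated with dichloroketene (Cl3CCOCl, Zn, DME/Et2O, 0 °C to rt) to give 4,4-dichloro-3-methoxy-2-(3-methylbut-2-en-1-yl)cyclobut-2-en-1-one F6. Reductive dechlorination (Zn, AcOH, TMEDA, EtOH, 0 °C) gives 3-methoxy-2-(3-methylbut-2-en-1-yl)cyclobut-2-en-1-one F7. Hydrolysis of this vinylogous methyl ester (1 M HCl, THF) brings the material back to the route at compound 9.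

Further compounds
F1 | step 8 | 1-[2,4,6-trihydroxy-3,5-bis(3-methylbut-2-en-1-yl)phenyl]ethan-1-one | CC(=O)c1c(O)c(CC=C(C)C)c(O)c(CC=C(C)C)c1O
F2 | step 8 | 1-[2,6-dihydroxy-4-methoxy-3,5-bis(3-methylbut-2-en-1-yl)phenyl]ethan-1-one | CC(=O)c1c(O)c(CC=C(C)C)c(OC)c(CC=C(C)C)c1O
F3 | step 12 | (E)-1-[4-methoxy-2,6-bis(methoxymethoxy)-3,5-bis(3-methylbut-2-en-1-yl)phenyl]-3-[4-(methoxymethoxy)phenyl]prop-2-en-1-one | COCOc1ccc(/C=C/C(=O)c2c(OCOC)c(CC=C(C)C)c(OC)c(CC=C(C)C)c2OCOC)cc1
F4 | step 12 | (E)-1-[2,6-dihydroxy-4-methoxy-3,5-bis(3-methylbut-2-en-1-yl)phenyl]-3-(4-hydroxyphenyl)prop-2-en-1-one | Oc1ccc(/C=C/C(=O)c2c(O)c(CC=C(C)C)c(OC)c(CC=C(C)C)c2O)cc1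
F5 | step 12 | racemic 5-hydroxy-2-(4-hydroxyphenyl)-7-methoxy-6,8-bis(3-methylbut-2-en-1-yl)-2,3-dihydro-4H-chromen-4-one | COc1c(CC=C(C)C)c(O)c2c(c1CC=C(C)C)OC(c1ccc(O)cc1)CC2=O
F6 | step 4 | 4,4-dichloro-3-methoxy-2-(3-methylbut-2-en-1-yl)cyclobut-2-en-1-one | O=C1C(CC=C(C)C)=C(OC)C1(Cl)Cl
F7 | step 4 | 3-methoxy-2-(3-methylbut-2-en-1-yl)cyclobut-2-en-1-one | O=C1CC(OC)=C1CC=C(C)C
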